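**Retrosynthetic overview** (benzodioxole numbering: C7a quaternary acetal carbon, C3a enol carbon, C5 ketone, C6 allyl carbon)
1. Target ⇒ des-allyl enone by allylation at C6, last step, trans to the side chain on C7a.
2. Des-allyl enone ⇒ cut of the ArCH2–CH(CH3) bond: a 3,4,5-trimethoxybenzyl cation donor plus (4E,5S)-4-ethylidene-1,3-dioxaspiro[4.4]nonan-7-one. Forming this bond triggers a 1,2-shift that enlarges the cyclopentanone by one carbon and gives the fused dioxolane/cyclohexenone directly.
3. Enabling feature: the O–CH2–O bridge spans the sp3 carbon C7a and the enol carbon C3a of the six-membered ring, an alpha-ketol held as a methylene acetal. Read backwards it is an exocyclic enol ether on a spiro dioxolane whose two acetal oxygens carry the cation before and after the shift; the C5 ketone makes the final proton loss irreversible.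
4. Spiro ketone ⇒ iodoetherification of an ethynyl carbinol hemiformal, then methyl coupling ((E)-olefin); carbinol from ethynyl addition to (R)-3-silyloxycyclopentanone, made from commercial (S)-4-silyloxycyclopentenone.
5. Ring order: cyclopentane (chiral pool) → spiro dioxolane → cyclohexenone by ring enlargement (spiro becomes fused). Chirality relay: silyloxy carbon → spiro carbon → C7a and side-chain CH → C6.

Key step: step 8

Remark: the target is read as (6R,7aR) with an (S) side-chain methine; C6 is alpha to the ketone and is therefore set last under substrate control.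

**Step 1**
Reactants: 1 (S)-4-[(tert-butyldimethylsilyl)oxy]cyclopent-2-en-1-one
Product: 2 (R)-3-[(tert-butyldimethylsilyl)oxy]cyclopentan-1-one
Conditions: H2 (1 atm), Pd/C, EtOAc, rt
Reagents that add atoms: none
Why: Heterogeneous hydrogenation of the enone C=C should leave the silyloxy stereocentre untouched (the descriptor changes from S to R only because the ring priorities change).

**Step 2**
Reactants: 2 (R)-3-[(tert-butyldimethylsilyl)oxy]cyclopentan-1-one; 3 ethynylmagnesium bromide
Product: 4 (1S,3R)-3-[(tert-butyldimethylsilyl)oxy]-1-ethynylcyclopentan-1-ol (OH and OTBS cis)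
Conditions: HC≡CMgBr, THF, −78 → 0 °C; then aq. NH4Cl
Reagents that add atoms: ethynylmagnesium bromide, C#C[Mg]Br
Why: 1,2-Addition of an alkynyl Grignard reagent to the ketone should occur mainly on the face opposite the bulky 3-silyloxy group (1,3-induction), giving the cis carbinol whose carbon later becomes the spiro atom.

**Step 3**
Reactants: 4 (1S,3R)-3-[(tert-butyldimethylsilyl)oxy]-1-ethynylcyclopentan-1-ol; 5 formaldehyde (used as paraformaldehyde)
Product: 7 tert-butyl{[(4E,5S,7R)-4-(iodomethylidene)-1,3-dioxaspiro[4.4]nonan-7-yl]oxy}dimethylsilane, via hemiformal 6 (not isolated)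
Conditions: (CH2O)n, I2, NaHCO3, MeCN, 0 °C → rt
Reagents that add atoms: formaldehyde (as paraformaldehyde), C=O; iodine, [I][I]
Why: Reversible hemiformal formation on the tertiary hydroxyl is followed by iodonium-triggered 5-exo-dig iodoetherification of the alkyne; anti addition of O and I across the triple bond should set the (E) geometry, with iodine trans to the ring oxygen and cis to the spiro carbon.

**Step 4**
Reactants: 7 tert-butyl{[(4E,5S,7R)-4-(iodomethylidene)-1,3-dioxaspiro[4.4]nonan-7-yl]oxy}dimethylsilane; 8 methylzinc chloride
Product: 9 tert-butyl{[(4E,5S,7R)-4-ethylidene-1,3-dioxaspiro[4.4]nonan-7-yl]oxy}dimethylsilane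
Conditions: MeZnCl, Pd(PPh3)4 (5 mol %), THF, rt → 45 °C
Reagents that add atoms: methylzinc chloride, C[Zn]Cl
Why: Negishi cross-coupling of the alkenyl iodide proceeds with retention of olefin geometry, so the methyl group should end up cis to the spiro carbon ((E)-ethylidene).

**Step 5**
Reactants: 9 tert-butyl{[(4E,5S,7R)-4-ethylidene-1,3-dioxaspiro[4.4]nonan-7-yl]oxy}dimethylsilane
Product: 10 (4E,5S,7R)-4-ethylidene-1,3-dioxaspiro[4.4]nonan-7-ol
Conditions: Bu4NF, THF, 0 °C → rt
Reagents that add atoms: none
Why: Fluoride cleavage of the silyl ether is non-acidic and should leave the acid-sensitive enol ether acetal intact.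

**Step 6**
Reactants: 10 (4E,5S,7R)-4-ethylidene-1,3-dioxaspiro[4.4]nonan-7-ol
Product: 11 (4E,5S)-4-ethylidene-1,3-dioxaspiro[4.4]nonan-7-one
Conditions: Pr4N[RuO4] (5 mol %), N-methylmorpholine N-oxide, 4 Å molecular sieves, CH2Cl2, rt
Reagents that add atoms: none
Why: Ley–Griffith oxidation of the secondary alcohol is neutral and should spare the enol ether; the spiro atom then remains as the only stereocentre and carries all the chirality.

**Step 7**
Reactants: 12 (3,4,5-trimethoxyphenyl)methanol; 13 trichloroacetonitrile
Product: 14 3,4,5-trimethoxybenzyl 2,2,2-trichloroacetimidate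
Conditions: Cl3CCN, DBU (10 mol %), CH2Cl2, 0 °C
Reagents that add atoms: trichloroacetonitrile, ClC(Cl)(Cl)C#N
Why: Base-catalysed addition of the benzylic alcohol to the nitrile (imidate formation) gives a benzyl cation donor that is activated by catalytic acid.

**Step 8**
Reactants: 11 (4E,5S)-4-ethylidene-1,3-dioxaspiro[4.4]nonan-7-one; 14 3,4,5-trimethoxybenzyl 2,2,2-trichloroacetimidate
Product: 17 (7aR)-7a-[(2S)-1-(3,4,5-trimethoxyphenyl)propan-2-yl]-7,7a-dihydro-1,3-benzodioxol-5(6H)-one, via spiro oxocarbenium ion 15 (not isolated), via ring-enlarged oxocarbenium ion 16 (not isolated)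
Conditions: 14 (1.4 equiv), TMSOTf (10 mol %), 4 Å molecular sieves, CH2Cl2, −78 → −30 °C; then Et3N
Reagents that add atoms: imidate 14 (gives the 3,4,5-trimethoxybenzyl group), COc1cc(COC(=N)C(Cl)(Cl)Cl)cc(OC)c1OC
Why: Proposed new method: the acid-activated imidate should transfer the 3,4,5-trimethoxybenzyl cation to the exocyclic enol ether carbon of 11 (new ArCH2–CH(CH3) bond) to give oxocarbenium ion 15, after which the ring bond C5–C9 shifts to the cationic carbon C4 while the acetal oxygen on C5 takes up the charge (16), and loss of the proton between this cation and the ketone gives the vinylogous ester, the proton being taken up by the next imidate molecule so that the acid stays catalytic. The closest known reaction type is the electrophile-induced semipinacol ring enlargement of 1-(1-alkoxyalkenyl)cycloalkanols, in which a proton, halonium ion or carbon electrophile adds to the enol ether and a ring bond migrates; here an acetal oxygen instead of a free hydroxyl ends the shift, and the acid-catalysed C-benzylation of enol ethers by benzylic imidates is the known first half. The cyclohexenone ring is formed not by closing a chain but by ring enlargement: a suprafacial 1,2-alkyl shift inserts the former exocyclic acetal carbon C4 into the cyclopentanone, which turns the spiro dioxolane into the fused one. The quaternary centre follows from chirality transfer, since C9 can only migrate onto the face of the planar cation on which the spiro junction holds it, so (5S) in 11 should become (7aR); the side-chain methine is fixed by the (E) olefin geometry together with attack of the benzyl cation anti to the migrating bond, which gives (S). The step needs migration of C9 and not C6 (C6 is alpha to the ketone and electron-poor, so it should migrate more slowly), C-benzylation ahead of protonation of the enol ether (the imidate is the strongest base present and there is no free hydroxyl to be O-benzylated), and anti facial selectivity (the spiro junction places the two candidate bonds on opposite faces of the enol ether, and the better donor bond C5–C9 assists attack from the face opposite to it).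

**Step 9**
Reactants: 17 (7aR)-7a-[(2S)-1-(3,4,5-trimethoxyphenyl)propan-2-yl]-7,7a-dihydro-1,3-benzodioxol-5(6H)-one; 18 allyl bromide
Product: 20 (6R,7aR)-6-(prop-2-en-1-yl)-7a-[(2S)-1-(3,4,5-trimethoxyphenyl)propan-2-yl]-7,7a-dihydro-1,3-benzodioxol-5(6H)-one, via lithium enolate 19 (not isolated)
Conditions: LiN(iPr)2, THF, −78 °C; allyl bromide, −78 → −30 °C
Reagents that add atoms: allyl bromide, C=CCBr
Why: Kinetic deprotonation of the vinylogous ester can only occur at C6 (C7a is quaternary), and SN2 allylation of the enolate should take place anti to the side chain on C7a, which the fused dioxolane forces into the pseudo-axial position; the cis epimer would suffer a 1,3-diaxial clash, so equilibration of this alpha centre should lead to the same (6R) product.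

**Compound list**
1 | (S)-4-[(tert-butyldimethylsilyl)oxy]cyclopent-2-en-1-one | O=C1C[C@H](O[Si](C)(C)C(C)(C)C)C=C1 | starting material
2 | (R)-3-[(tert-butyldimethylsilyl)oxy]cyclopentan-1-one | O=C1C[C@H](O[Si](C)(C)C(C)(C)C)CC1 | intermediate
3 | ethynylmagnesium bromide | C#C[Mg]Br | starting material
4 | (1S,3R)-3-[(tert-butyldimethylsilyl)oxy]-1-ethynylcyclopentan-1-ol | C#C[C@]1(O)CC[C@@H](O[Si](C)(C)C(C)(C)C)C1 | intermediate
5 | formaldehyde (used as paraformaldehyde) | C=O | starting material
6 | {[(1S,3R)-3-[(tert-butyldimethylsilyl)oxy]-1-ethynylcyclopentyl]oxy}methanol (hemiformal) | C#C[C@]1(OCO)CC[C@@H](O[Si](C)(C)C(C)(C)C)C1 | intermediate (not isolated)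
7 | tert-butyl{[(4E,5S,7R)-4-(iodomethylidene)-1,3-dioxaspiro[4.4]nonan-7-yl]oxy}dimethylsilane | I/C=C1/OCO[C@]12CC[C@@H](O[Si](C)(C)C(C)(C)C)C2 | intermediate
8 | methylzinc chloride | C[Zn]Cl | starting material
9 | tert-butyl{[(4E,5S,7R)-4-ethylidene-1,3-dioxaspiro[4.4]nonan-7-yl]oxy}dimethylsilane | C/C=C1/OCO[C@]12CC[C@@H](O[Si](C)(C)C(C)(C)C)C2 | intermediate
10 | (4E,5S,7R)-4-ethylidene-1,3-dioxaspiro[4.4]nonan-7-ol | C/C=C1/OCO[C@]12CC[C@@H](O)C2 | intermediate
11 | (4E,5S)-4-ethylidene-1,3-dioxaspiro[4.4]nonan-7-one | C/C=C1/OCO[C@]12CCC(=O)C2 | intermediate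
12 | (3,4,5-trimethoxyphenyl)methanol | COc1cc(CO)cc(OC)c1OC | starting material
13 | trichloroacetonitrile | ClC(Cl)(Cl)C#N | starting material
14 | 3,4,5-trimethoxybenzyl 2,2,2-trichloroacetimidate | COc1cc(COC(=N)C(Cl)(Cl)Cl)cc(OC)c1OC | intermediate
15 | spiro oxocarbenium ion (benzylated at the former ethylidene carbon, cation on the acetal carbon C4) | C[C@@H](Cc1cc(OC)c(OC)c(OC)c1)C1=[O+]CO[C@]12CCC(=O)C2 | intermediate (not isolated)
16 | ring-enlarged oxocarbenium ion (fused dioxolane, cation on the future C3a) | C[C@@H](Cc1cc(OC)c(OC)c(OC)c1)[C@]12CCC(=O)CC1=[O+]CO2 | intermediate (not isolated)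
17 | (7aR)-7a-[(2S)-1-(3,4,5-trimethoxyphenyl)propan-2-yl]-7,7a-dihydro-1,3-benzodioxol-5(6H)-one | O=C1CC[C@]2([C@@H](C)Cc3cc(OC)c(OC)c(OC)c3)OCOC2=C1 | intermediate
18 | allyl bromide | C=CCBr | starting material
19 | lithium enolate of 17 (C5–O–Li, C5=C6) | [Li]OC1=CC[C@]2([C@@H](C)Cc3cc(OC)c(OC)c(OC)c3)OCOC2=C1 | intermediate (not isolated)
20 | (6R,7aR)-6-(prop-2-en-1-yl)-7a-[(2S)-1-(3,4,5-trimethoxyphenyl)propan-2-yl]-7,7a-dihydro-1,3-benzodioxol-5(6H)-one | C=CC[C@@H]1C[C@]2([C@@H](C)Cc3cc(OC)c(OC)c(OC)c3)OCOC2=CC1=O | target

**Total step count:** 9. **Longest linear sequence:** 8 steps (1–6, 8, 9); step 7 prepares the benzyl donor.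

**Steps most likely to fail**

Step 8 (Proposed new method). The first cation 15 may be diverted before the ring bond shifts: by proton loss to a tetrasubstituted enol ether, by ring closure onto the electron-rich arene, or by capture. The enol ether may also be protonated instead of benzylated, and the benzyl donor may condense with itself. The fallback uses known reactions only; it sets out from 11 (with 14) and comes back at 17. The cascade is split. Enol ether 11 is C-benzylated with 14 and BF3·OEt2 in CH2Cl2 at −78 °C and quenched cold with aqueous NaHCO3. This is a Lewis-acid alkylation of an enol ether by a benzylic cation with hydrolytic work-up; water opens the acetal cation, formaldehyde is lost, and the product should be the alpha-ketol (3S)-3-hydroxy-3-[(2S)-2-methyl-3-(3,4,5-trimethoxyphenyl)propanoyl]cyclopentan-1-one F1. An acyloin (alpha-ketol) rearrangement with Al(OtBu)3 in toluene follows. This is the ring enlargement known for 1-acylcyclopentanols, pulled forward here by the cyclic 1,3-diketone that forms. In the chelated ketol the same ring carbon should move onto the same face, giving (4R)-4-hydroxy-4-[(2S)-1-(3,4,5-trimethoxyphenyl)propan-2-yl]cyclohexane-1,3-dione F2. CH2BrCl and Cs2CO3 in DMF then bridge the tertiary hydroxyl and the neighbouring enol oxygen as the methylene acetal, which is 17. In F1 the side-chain methine is alpha to a ketone and may epimerise, so the epimers would be separated at F2; the beta-hydroxy ketone in F1 also calls for mild, non-basic handling.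

Step 3. The standing amount of hemiformal on the hindered tertiary hydroxyl may be too small, so that iodonium-induced ring enlargement of the alkynyl carbinol or iodination at the alkyne terminus outruns the cyclisation. The fallback sets out from 4 and comes back at 7. The acetal tether is installed covalently first: MOMCl and iPr2NEt in CH2Cl2 give (1S,3R)-3-[(tert-butyldimethylsilyl)oxy]-1-ethynyl-1-(methoxymethoxy)cyclopentane F3. Treatment with I2 in MeCN then lets the distal acetal oxygen attack the iodonium-activated alkyne (5-exo-dig, anti), and the oxonium ion loses its methyl group to iodide, which should give 7 with the same (E) geometry.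

Step 2. Facial selectivity may be poor in the addition to a flexible cyclopentanone whose directing group sits two carbons away. The fallback sets out from 1 and comes back at 4; it moves the addition to the flat enone, where the silyloxy group shields one face more effectively. Lithium (trimethylsilyl)acetylide in THF at −78 °C should add anti to the silyloxy group to give (1R,4S)-4-[(tert-butyldimethylsilyl)oxy]-1-[(trimethylsilyl)ethynyl]cyclopent-2-en-1-ol F4. Diimide (2-nitrobenzenesulfonyl hydrazide, Et3N, CH2Cl2) should reduce the ring alkene faster than the silyl-capped alkyne, giving (1S,3R)-3-[(tert-butyldimethylsilyl)oxy]-1-[(trimethylsilyl)ethynyl]cyclopentan-1-ol F5. K2CO3 in MeOH removes the alkynyl silyl group and gives 4.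

**Further compounds**
F1 | step 8 | (3S)-3-hydroxy-3-[(2S)-2-methyl-3-(3,4,5-trimethoxyphenyl)propanoyl]cyclopentan-1-one | C[C@@H](Cc1cc(OC)c(OC)c(OC)c1)C(=O)[C@]1(O)CCC(=O)C1
F2 | step 8 | (4R)-4-hydroxy-4-[(2S)-1-(3,4,5-trimethoxyphenyl)propan-2-yl]cyclohexane-1,3-dione | C[C@@H](Cc1cc(OC)c(OC)c(OC)c1)[C@]1(O)CCC(=O)CC1=O
F3 | step 3 | (1S,3R)-3-[(tert-butyldimethylsilyl)oxy]-1-ethynyl-1-(methoxymethoxy)cyclopentane | C#C[C@]1(OCOC)CC[C@@H](O[Si](C)(C)C(C)(C)C)C1
F4 | step 2 | (1R,4S)-4-[(tert-butyldimethylsilyl)oxy]-1-[(trimethylsilyl)ethynyl]cyclopent-2-en-1-ol | C[Si](C)(C)C#C[C@]1(O)C=C[C@@H](O[Si](C)(C)C(C)(C)C)C1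
F5 | step 2 | (1S,3R)-3-[(tert-butyldimethylsilyl)oxy]-1-[(trimethylsilyl)ethynyl]cyclopentan-1-ol | C[Si](C)(C)C#C[C@]1(O)CC[C@@H](O[Si](C)(C)C(C)(C)C)C1
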